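Everything rests on cutting the C3–C4 bond of ring C. C3 (the carbinol) and C4 (the ketone) are both oxygen-bearing carbons held side by side by the C2–O1–C8a–C4a bridge to ring A, so one oxidation level down the bond joins two aldehyde carbons. A samarium diiodide pinacol cyclisation of an (R)-dialdehyde makes this bond, closes ring C and sets C3 and C4 in one operation, under the control of C2. The precursor carries a ring A salicylaldehyde unit with both MOM ethers and the 1,1-dimethylallyl group in place, ether-linked to an α-aryl acetaldehyde arm whose C2 centre comes from (S)-4-hydroxymandelic acid by Mitsunobu inversion.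

Key step: step 11

Remark: 2,4,6-trihydroxybenzaldehyde, prenyl bromide and (S)-4-hydroxymandelic acid are taken as commercial; benzaldehyde numbering is used for compounds 1–8 and flavonoid numbering (O1, C2–C4, C4a–C8a, rings A, B, C) from compound 12 on.

Step 1
Reactants: 1 2,4,6-trihydroxybenzaldehyde; 2 prenyl bromide (1-bromo-3-methylbut-2-ene)
Product: 3 2,6-dihydroxy-4-[(3-methylbut-2-en-1-yl)oxy]benzaldehyde
Conditions: K2CO3 (1.0 equiv), acetone, rt
Reagents that add atoms: none
Why: Williamson ether synthesis, in which one equivalent of weak base ionises only the 4-OH (para to the formyl group and not hydrogen-bonded, hence the most acidic) so that the allylic bromide should alkylate this oxygen while the two chelated ortho hydroxyls stay free.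

Step 2
Reactants: 3 2,6-dihydroxy-4-[(3-methylbut-2-en-1-yl)oxy]benzaldehyde
Product: 4 2-hydroxy-4-[(3-methylbut-2-en-1-yl)oxy]-6-[(triisopropylsilyl)oxy]benzaldehyde
Conditions: TIPSCl (1.05 equiv), imidazole, DMF, 0 °C to rt
Reagents that add atoms: triisopropylsilyl chloride, CC(C)[Si](Cl)(C(C)C)C(C)C
Why: Silyl ether formation on one of two equivalent hydroxyls, so no regiochemical choice arises, and the remaining OH is then locked in the hydrogen bond to the formyl oxygen and should not take a second bulky silyl group; this marks the oxygen that later becomes O1.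

Step 3
Reactants: 4 2-hydroxy-4-[(3-methylbut-2-en-1-yl)oxy]-6-[(triisopropylsilyl)oxy]benzaldehyde
Product: 6 2,4-dihydroxy-3-(2-methylbut-3-en-2-yl)-6-[(triisopropylsilyl)oxy]benzaldehyde, via ortho-dienone 5 (not isolated)
Conditions: PhNEt2, 180 °C
Reagents that add atoms: none
Why: Aromatic Claisen rearrangement ([3,3] shift with allyl inversion, which turns the O-prenyl group into the C-bound 1,1-dimethylallyl group), in which the para position is blocked by the formyl group and C3 is preferred over C5 because the hydrogen-bonded 2-hydroxybenzaldehyde unit fixes the C3=C4 double bond (as in the rearrangement of 4-allyloxy-2-hydroxybenzaldehydes to 3-allyl products) while C5 is shielded by the neighbouring silyl ether, after which dienone 5 tautomerises to the phenol.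

Step 4
Reactants: 6 2,4-dihydroxy-3-(2-methylbut-3-en-2-yl)-6-[(triisopropylsilyl)oxy]benzaldehyde
Product: 7 2,4-bis(methoxymethoxy)-3-(2-methylbut-3-en-2-yl)-6-[(triisopropylsilyl)oxy]benzaldehyde
Conditions: NaH, MOMCl, DMF, 0 °C
Reagents that add atoms: chloromethyl methyl ether, COCCl
Why: Williamson-type MOM ether formation, for which NaH ionises both the free 4-OH and the chelated, hindered 2-OH and the small electrophile caps both, with no stereocentre yet present and the hindered aryl silyl ether inert.

Step 5
Reactants: 7 2,4-bis(methoxymethoxy)-3-(2-methylbut-3-en-2-yl)-6-[(triisopropylsilyl)oxy]benzaldehyde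
Product: 8 6-hydroxy-2,4-bis(methoxymethoxy)-3-(2-methylbut-3-en-2-yl)benzaldehyde
Conditions: Bu4NF, AcOH, THF, 0 °C
Reagents that add atoms: none
Why: Fluoride-mediated desilylation, which cleaves only the Si–O bond (strong Si–F bond, phenoxide ortho to the formyl group as leaving group) and leaves MOM ethers, aldehyde and alkene untouched, so that the single free phenol sits para to the 1,1-dimethylallyl group.

Step 6
Reactants: 9 (S)-4-hydroxymandelic acid
Product: 10 methyl (S)-2-hydroxy-2-(4-hydroxyphenyl)acetate
Conditions: MeI, KHCO3, DMF, rt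
Reagents that add atoms: iodomethane, CI
Why: Carboxylate O-alkylation (SN2 esterification), in which KHCO3 ionises only the carboxylic acid, so the phenol is not methylated and the benzylic stereocentre, never exposed to acid, keeps its configuration.

Step 7
Reactants: 10 methyl (S)-2-hydroxy-2-(4-hydroxyphenyl)acetate
Product: 11 methyl (S)-2-hydroxy-2-[4-(methoxymethoxy)phenyl]acetate
Conditions: MOMCl, K2CO3, acetone, 0 °C to rt
Reagents that add atoms: chloromethyl methyl ether, COCCl
Why: Williamson-type MOM protection, in which K2CO3 deprotonates the phenol but not the secondary α-hydroxy ester, so only the phenolic oxygen should react and the stereocentre is preserved.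

Step 8
Reactants: 8 6-hydroxy-2,4-bis(methoxymethoxy)-3-(2-methylbut-3-en-2-yl)benzaldehyde; 11 methyl (S)-2-hydroxy-2-[4-(methoxymethoxy)phenyl]acetate
Product: 12 methyl (R)-2-[2-formyl-3,5-bis(methoxymethoxy)-4-(2-methylbut-3-en-2-yl)phenoxy]-2-[4-(methoxymethoxy)phenyl]acetate
Conditions: PPh3, DIAD, toluene, 0 °C to rt
Reagents that add atoms: none
Why: Mitsunobu etherification, in which the acidic, unhindered salicylaldehyde phenol displaces the alkoxyphosphonium of 11 by SN2 with inversion, turning the (S)-carbinol into the (R)-aryl ether that becomes C2, while the adjacent ester disfavours ionisation of the 4-alkoxybenzylic centre that would erode the configuration.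

Step 9
Reactants: 12 methyl (R)-2-[2-formyl-3,5-bis(methoxymethoxy)-4-(2-methylbut-3-en-2-yl)phenoxy]-2-[4-(methoxymethoxy)phenyl]acetate
Product: 13 (R)-2-[2-(hydroxymethyl)-3,5-bis(methoxymethoxy)-4-(2-methylbut-3-en-2-yl)phenoxy]-2-[4-(methoxymethoxy)phenyl]ethan-1-ol
Conditions: LiAlH4, THF, −20 to 0 °C
Reagents that add atoms: none
Why: Hydride reduction with LiAlH4 should take the aryl aldehyde and the ester to the diol faster than the ester can enolise, so C2 keeps its configuration and loses its acidic neighbour, and reducing both carbonyls together avoids a separate masking of the aryl aldehyde.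

Step 10
Reactants: 13 (R)-2-[2-(hydroxymethyl)-3,5-bis(methoxymethoxy)-4-(2-methylbut-3-en-2-yl)phenoxy]-2-[4-(methoxymethoxy)phenyl]ethan-1-ol
Product: 14 (R)-2-[2-formyl-3,5-bis(methoxymethoxy)-4-(2-methylbut-3-en-2-yl)phenoxy]-2-[4-(methoxymethoxy)phenyl]acetaldehyde
Conditions: Dess–Martin periodinane, NaHCO3, CH2Cl2, 0 °C; filtered cold and used at once without chromatography
Reagents that add atoms: none
Why: Dess–Martin oxidation of both primary alcohols under buffered, base-free conditions should give the dialdehyde without enolising the α-aryl α-aryloxy aldehyde, and making it immediately before use keeps the configurationally labile C2 centre from standing.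

Step 11
Reactants: 14 (R)-2-[2-formyl-3,5-bis(methoxymethoxy)-4-(2-methylbut-3-en-2-yl)phenoxy]-2-[4-(methoxymethoxy)phenyl]acetaldehyde
Product: 15 (2R,3S,4S)-5,7-bis(methoxymethoxy)-2-[4-(methoxymethoxy)phenyl]-6-(2-methylbut-3-en-2-yl)-3,4-dihydro-2H-chromene-3,4-diol (2,3-trans-3,4-cis)
Conditions: SmI2 (2.3 equiv, added slowly), t-BuOH (2 equiv), THF (0.01 M), −78 °C
Reagents that add atoms: none
Why: Electron transfer from divalent samarium to one aldehyde gives a samarium-bound ketyl whose carbon adds to the second, samarium-activated aldehyde, and a second electron transfer turns the resulting alkoxy radical into the diolate of trivalent samarium, which is protonated on work-up. The closest known reaction type is the SmI2-mediated intramolecular pinacol coupling of 1,6-dialdehydes to cis-cyclohexane-1,2-diols, including α-alkoxy aldehydes. Ring C is closed in a 6-exo-trig mode through the new C3–C4 bond. C3 is controlled by the C2 centre, whose aryl group sits pseudo-equatorial in the chair-like transition state so that the C3 oxygen takes the equatorial place trans to it, and C4 is controlled by the samarium bridge between the two oxygens, which holds the C4 oxygen cis to the C3 oxygen and pseudo-axial, away from the peri C5 OMOM group. The step needs C–C bond formation to outrun a second reduction of the ketyl at C3 (which would expel the aryloxide from C2) and simple reduction to the alcohols, and this is secured by the short, rigid ortho tether that holds the two carbonyls within bonding distance, the low temperature, the absence of HMPA and the slow addition of the reductant.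

Step 12
Reactants: 15 (2R,3S,4S)-5,7-bis(methoxymethoxy)-2-[4-(methoxymethoxy)phenyl]-6-(2-methylbut-3-en-2-yl)-3,4-dihydro-2H-chromene-3,4-diol
Product: 16 (2R,3R)-3-hydroxy-5,7-bis(methoxymethoxy)-2-[4-(methoxymethoxy)phenyl]-6-(2-methylbut-3-en-2-yl)-2,3-dihydro-4H-chromen-4-one
Conditions: DDQ (1.2 equiv), 1,4-dioxane, rt
Reagents that add atoms: none
Why: DDQ oxidation of an electron-rich benzylic alcohol, in which hydride is abstracted at C4 because the cation is stabilised by the three oxygen substituents of ring A, so the aliphatic C3 hydroxyl and the less activated C2–H next to ring B should be left alone (as in the selective benzylic oxidation of arylglycerol ethers), the C4 centre is erased and C2 and C3 are not touched.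

Step 13
Reactants: 16 (2R,3R)-3-hydroxy-5,7-bis(methoxymethoxy)-2-[4-(methoxymethoxy)phenyl]-6-(2-methylbut-3-en-2-yl)-2,3-dihydro-4H-chromen-4-one
Product: 17 (2R,3R)-3,5,7-trihydroxy-2-(4-hydroxyphenyl)-6-(2-methylbut-3-en-2-yl)-2,3-dihydro-4H-chromen-4-one
Conditions: HCl (aq), MeOH, 45 °C
Reagents that add atoms: none
Why: Acid-catalysed acetal exchange (methanolysis of the three MOM ethers) should free the phenols, the (2R,3R)-trans arrangement being the thermodynamically preferred one under dilute acid and the monosubstituted alkene of the 1,1-dimethylallyl group too weakly basic to be protonated.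

Compound list
1 | 2,4,6-trihydroxybenzaldehyde | O=Cc1c(O)cc(O)cc1O | starting material
2 | prenyl bromide (1-bromo-3-methylbut-2-ene) | CC(C)=CCBr | starting material
3 | 2,6-dihydroxy-4-[(3-methylbut-2-en-1-yl)oxy]benzaldehyde | O=Cc1c(O)cc(OCC=C(C)C)cc1O | intermediate
4 | 2-hydroxy-4-[(3-methylbut-2-en-1-yl)oxy]-6-[(triisopropylsilyl)oxy]benzaldehyde | O=Cc1c(O)cc(OCC=C(C)C)cc1O[Si](C(C)C)(C(C)C)C(C)C | intermediate
5 | 2-hydroxy-3-(2-methylbut-3-en-2-yl)-4-oxo-6-[(triisopropylsilyl)oxy]cyclohexa-1,5-diene-1-carbaldehyde (ortho-dienone, racemic at the sp3 carbon, not isolated) | O=CC1=C(O)C(C(C)(C)C=C)C(=O)C=C1O[Si](C(C)C)(C(C)C)C(C)C | intermediate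
6 | 2,4-dihydroxy-3-(2-methylbut-3-en-2-yl)-6-[(triisopropylsilyl)oxy]benzaldehyde | O=Cc1c(O)c(C(C)(C)C=C)c(O)cc1O[Si](C(C)C)(C(C)C)C(C)C | intermediate
7 | 2,4-bis(methoxymethoxy)-3-(2-methylbut-3-en-2-yl)-6-[(triisopropylsilyl)oxy]benzaldehyde | O=Cc1c(OCOC)c(C(C)(C)C=C)c(OCOC)cc1O[Si](C(C)C)(C(C)C)C(C)C | intermediate
8 | 6-hydroxy-2,4-bis(methoxymethoxy)-3-(2-methylbut-3-en-2-yl)benzaldehyde | O=Cc1c(OCOC)c(C(C)(C)C=C)c(OCOC)cc1O | intermediate
9 | (S)-4-hydroxymandelic acid | O=C(O)[C@@H](O)c1ccc(O)cc1 | starting material
10 | methyl (S)-2-hydroxy-2-(4-hydroxyphenyl)acetate | COC(=O)[C@@H](O)c1ccc(O)cc1 | intermediate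
11 | methyl (S)-2-hydroxy-2-[4-(methoxymethoxy)phenyl]acetate | COC(=O)[C@@H](O)c1ccc(OCOC)cc1 | intermediate
12 | methyl (R)-2-[2-formyl-3,5-bis(methoxymethoxy)-4-(2-methylbut-3-en-2-yl)phenoxy]-2-[4-(methoxymethoxy)phenyl]acetate | COC(=O)[C@H](Oc1cc(OCOC)c(C(C)(C)C=C)c(OCOC)c1C=O)c1ccc(OCOC)cc1 | intermediate
13 | (R)-2-[2-(hydroxymethyl)-3,5-bis(methoxymethoxy)-4-(2-methylbut-3-en-2-yl)phenoxy]-2-[4-(methoxymethoxy)phenyl]ethan-1-ol | OC[C@H](Oc1cc(OCOC)c(C(C)(C)C=C)c(OCOC)c1CO)c1ccc(OCOC)cc1 | intermediate
14 | (R)-2-[2-formyl-3,5-bis(methoxymethoxy)-4-(2-methylbut-3-en-2-yl)phenoxy]-2-[4-(methoxymethoxy)phenyl]acetaldehyde | O=C[C@@H](c1ccc(OCOC)cc1)Oc1cc(OCOC)c(C(C)(C)C=C)c(OCOC)c1C=O | intermediate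
15 | (2R,3S,4S)-5,7-bis(methoxymethoxy)-2-[4-(methoxymethoxy)phenyl]-6-(2-methylbut-3-en-2-yl)-3,4-dihydro-2H-chromene-3,4-diol | C=CC(C)(C)c1c(OCOC)cc2c(c1OCOC)[C@H](O)[C@H](O)[C@@H](c1ccc(OCOC)cc1)O2 | intermediate
16 | (2R,3R)-3-hydroxy-5,7-bis(methoxymethoxy)-2-[4-(methoxymethoxy)phenyl]-6-(2-methylbut-3-en-2-yl)-2,3-dihydro-4H-chromen-4-one | C=CC(C)(C)c1c(OCOC)cc2c(c1OCOC)C(=O)[C@H](O)[C@@H](c1ccc(OCOC)cc1)O2 | intermediate
17 | (2R,3R)-3,5,7-trihydroxy-2-(4-hydroxyphenyl)-6-(2-methylbut-3-en-2-yl)-2,3-dihydro-4H-chromen-4-one | C=CC(C)(C)c1c(O)cc2c(c1O)C(=O)[C@H](O)[C@@H](c1ccc(O)cc1)O2 | target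

Total step count: 13. Longest linear sequence: 11 steps (steps 1–5 and 8–13, from 1 to 17).

Steps most likely to fail

Step 11 (key step). What may go wrong: a second electron transfer to the ketyl at C3 before ring closure, which expels the ring A aryloxide from C2, or enolisation of 14 that erodes C2. Fallback: dialdehyde 14 is coupled instead with the divalent vanadium reagent [V2Cl3(THF)6]2[Zn2Cl6], made from VCl3(THF)3 and zinc dust in CH2Cl2 at rt. The α-aryloxy aldehyde is then held as a five-membered chelate on vanadium and the C3–C4 bond forms inside a dinuclear metal template, not from a free ketyl that can be reduced further. Low-valent vanadium pinacol coupling of this kind is established for configurationally labile α-heteroatom aldehydes. The fallback sets out from 14 and returns at diol 15; it makes no new compound (F0).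

Step 12. What may go wrong: ionisation of the C4 carbinol by the acidic hydroquinone by-product, hydride abstraction at C2, or slow oxidation because the C4–H bond of the 3,4-cis diol is poorly aligned with ring A. Fallback: from 15 the less hindered C3 hydroxyl is silylated (Et3SiOTf, 2,6-lutidine, CH2Cl2, −78 °C; the C4 hydroxyl is screened by the peri C5 OMOM group) to give the (2R,3S,4S)-3-O-triethylsilyl ether F1. Dess–Martin oxidation of the remaining C4 carbinol (NaHCO3, CH2Cl2) should give the (2R,3R)-3-triethylsilyloxy ketone F2. HCl in MeOH then removes the silyl group together with the three MOM groups, so the fallback returns at target 17.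

Step 3. What may go wrong: migration to C5 next to the silyl ether instead of C3, which would end in the 8-substituted series, or further reaction of the product phenol with its own alkene at 180 °C. Fallback: the rearrangement is moved to the symmetric ether 3, whose two ortho carbons are identical (PhNEt2, 180 °C), to give 2,4,6-trihydroxy-3-(2-methylbut-3-en-2-yl)benzaldehyde F3. The non-chelated 4-OH is capped (MOMCl 1 equiv, iPr2NEt, CH2Cl2, 0 °C) to give 2,6-dihydroxy-4-(methoxymethoxy)-3-(2-methylbut-3-en-2-yl)benzaldehyde F4. The only hydroxyl without a quaternary ortho neighbour is silylated (TIPSCl, imidazole, DMF) to give 2-hydroxy-4-(methoxymethoxy)-3-(2-methylbut-3-en-2-yl)-6-[(triisopropylsilyl)oxy]benzaldehyde F5. NaH and MOMCl in DMF then cap the last hydroxyl, and the fallback returns at 7.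

Further compounds
F0 | step 11 | none | none
F1 | step 12 | (2R,3S,4S)-5,7-bis(methoxymethoxy)-2-[4-(methoxymethoxy)phenyl]-6-(2-methylbut-3-en-2-yl)-3-[(triethylsilyl)oxy]-3,4-dihydro-2H-chromen-4-ol | C=CC(C)(C)c1c(OCOC)cc2c(c1OCOC)[C@H](O)[C@H](O[Si](CC)(CC)CC)[C@@H](c1ccc(OCOC)cc1)O2
F2 | step 12 | (2R,3R)-5,7-bis(methoxymethoxy)-2-[4-(methoxymethoxy)phenyl]-6-(2-methylbut-3-en-2-yl)-3-[(triethylsilyl)oxy]-2,3-dihydro-4H-chromen-4-one | C=CC(C)(C)c1c(OCOC)cc2c(c1OCOC)C(=O)[C@H](O[Si](CC)(CC)CC)[C@@H](c1ccc(OCOC)cc1)O2
F3 | step 3 | 2,4,6-trihydroxy-3-(2-methylbut-3-en-2-yl)benzaldehyde | O=Cc1c(O)c(C(C)(C)C=C)c(O)cc1O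
F4 | step 3 | 2,6-dihydroxy-4-(methoxymethoxy)-3-(2-methylbut-3-en-2-yl)benzaldehyde | O=Cc1c(O)c(C(C)(C)C=C)c(OCOC)cc1O
F5 | step 3 | 2-hydroxy-4-(methoxymethoxy)-3-(2-methylbut-3-en-2-yl)-6-[(triisopropylsilyl)oxy]benzaldehyde | O=Cc1c(O)c(C(C)(C)C=C)c(OCOC)cc1O[Si](C(C)C)(C(C)C)C(C)C
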